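**Plan**

- Labdane numbering is used (ring A = C1–C5 and C10; ring B = C5–C10; side chain C11–C16; C17 = exocyclic CH2; C18 = the CH2O carbon on C4). The retrosynthesis cuts the C18–O acyl bond, C8=C17 (Wittig), C9–C11 (Negishi) and C4–C18 (aldol with formaldehyde), then C1–C2 and C5–C10 together (intramolecular Diels–Alder). The resulting acyclic triene is cut at C9–C10 (Weinreb ketone synthesis), C4=C5 (cross-metathesis) and C6–C7 (epoxide opening).
- Enabling feature: in ring A the bonds C1–C2 and C5–C10 flank the C1–C10 bond and face the chain C2–C3–C4–C5, so C2=C3–C4=C5 can act as diene and C10=C1 as dienophile, while C6–C9 of ring B already tie C5 to C10 as a four-carbon tether. C3, C8 and C9 end as CH2, C=CH2 and CH and can therefore carry helper oxygen.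
- Helpers, each with a second job: the C9 ketone activates the dienophile and later becomes the enol triflate for C9–C11. The C8 methoxy group (from (S)-glycidate) gives chelation and face control and later the C8 ketone for the methylene. The C3 silyloxy group activates the diene, gives the regiodefined enol ether for the C4 quaternary centre, and is then removed by tosylhydrazone reduction.
- Forward order: linear C2–C10 chain, then rings A and B in one step, C4 quaternary centre, C3 deoxygenation, side chain at C9, C8 methylene, coumarate, deprotection.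
- Stereochemistry: C8 (chiral pool) sets C10 and C5 and is then erased; C4 is set by attack anti to the C10 methyl; C9 by protonation and equilibration next to the C8 ketone; C13 comes from (R)-3-methylglutaric acid monomethyl ester; the cinnamate E geometry comes from the reagent.

Key step: step 7

**Route**

Step 1
Reactants: 1 methyl (2S)-oxirane-2-carboxylate
Product: 2 methyl (2S)-2-hydroxyhex-5-enoate
Conditions: CH2=CHCH2MgBr, CuI (10 mol%), THF, −78 → −40 °C; aq. NH4Cl
Reagents that add atoms: allylmagnesium bromide, C=CC[Mg]Br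
Why: copper-catalysed Grignard opening of the epoxide at the unsubstituted carbon (SN2 at C7) should outrun ester attack at low temperature and leaves the C8 stereocentre untouched.

Step 2
Reactants: 2 methyl (2S)-2-hydroxyhex-5-enoate
Product: 3 methyl (2S)-2-methoxyhex-5-enoate
Conditions: MeI, Ag2O, MeCN, rt, dark
Reagents that add atoms: iodomethane, CI
Why: silver-oxide-mediated O-methylation (Purdie-type Williamson etherification) works without strong base, so the α-stereocentre of the hydroxy ester should not epimerise.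

Step 3
Reactants: 3 methyl (2S)-2-methoxyhex-5-enoate
Product: 4 (2S)-N,2-dimethoxy-N-methylhex-5-enamide
Conditions: MeNH(OMe)·HCl, iPrMgCl, THF, −20 → 0 °C
Reagents that add atoms: N,O-dimethylhydroxylamine hydrochloride, CNOC.Cl
Why: aminolysis of the ester by the magnesium amide gives the Weinreb amide, a reaction known to preserve α-alkoxy stereocentres.

Step 4
Reactants: 4 (2S)-N,2-dimethoxy-N-methylhex-5-enamide; 5 3-methylbut-3-en-2-one
Product: 6 (2S,5E)-N,2-dimethoxy-N,6-dimethyl-7-oxooct-5-enamide
Conditions: 5 (5 equiv), second-generation Hoveyda–Grubbs catalyst RuCl2(SIMes)(=CH-C6H4-2-OiPr) (5 mol%), CH2Cl2, 40 °C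
Reagents that add atoms: none
Why: olefin cross-metathesis of a terminal alkene with a 1,1-disubstituted enone should give the trisubstituted enone as the thermodynamically preferred E isomer, which does not re-enter metathesis.

Step 5
Reactants: 6 (2S,5E)-N,2-dimethoxy-N,6-dimethyl-7-oxooct-5-enamide
Product: 7 (2S,5E)-N,2-dimethoxy-N,6-dimethyl-7-[(triisopropylsilyl)oxy]octa-5,7-dienamide
Conditions: iPr3SiOTf, Et3N, CH2Cl2, −78 → 0 °C
Reagents that add atoms: triisopropylsilyl trifluoromethanesulfonate, CC(C)[Si](C(C)C)(C(C)C)OS(=O)(=O)C(F)(F)F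
Why: soft enolisation of the methyl ketone at its α′ methyl group gives the cross-conjugated 2-silyloxy diene, while the amide α-hydrogen is not acidic enough to react.

Step 6
Reactants: 7 (2S,5E)-N,2-dimethoxy-N,6-dimethyl-7-[(triisopropylsilyl)oxy]octa-5,7-dienamide
Product: 8 (4S,7E)-4-methoxy-2,8-dimethyl-9-[(triisopropylsilyl)oxy]deca-1,7,9-trien-3-one
Conditions: CH2=C(CH3)MgBr, THF, −78 → −20 °C; cold pH 7 buffer; crude 8 kept cold and used at once
Reagents that add atoms: isopropenylmagnesium bromide, CC(=C)[Mg]Br
Why: Weinreb ketone synthesis, in which the chelated tetrahedral intermediate prevents over-addition and protects the C8 stereocentre, so that the reactive enone is released only on quenching.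

Step 7
Reactants: 8 (4S,7E)-4-methoxy-2,8-dimethyl-9-[(triisopropylsilyl)oxy]deca-1,7,9-trien-3-one
Product: 9 (2S,4aR,8aR)-2-methoxy-5,8a-dimethyl-6-[(triisopropylsilyl)oxy]-3,4,4a,7,8,8a-hexahydronaphthalen-1(2H)-one
Conditions: MgBr2·OEt2 (2 equiv), CH2Cl2, −78 → −20 °C
Reagents that add atoms: none
Why: MgBr2 is held between the C9 carbonyl and the C8 methoxy oxygen, which lowers the enone LUMO, and the electron-rich diene C2=C3(OSiiPr3)–C4(CH3)=C5 adds suprafacially across C10=C1 in a concerted but asynchronous normal-demand [4+2] cycloaddition in which C2–C1 bonding (Mukaiyama–Michael character) runs ahead of C5–C10 bonding and the C3 silyl enol ether is regenerated. The closest known reaction type is the Lewis-acid-promoted type 1 intramolecular Diels–Alder reaction of 1,7,9-decatrien-3-ones, combined with chelation-controlled face selection as known for α′-alkoxy enone dienophiles. Ring A is closed as a cyclohexene by both new σ bonds (C1–C2 and C5–C10), while ring B is closed by the C5–C10 bond alone, in the fused mode, through the four-carbon tether C6–C9 in a chair-like arrangement. The quaternary centre C10 is controlled by C8: in the chelate the methoxy group is syn-periplanar to C9=O and hence equatorial on the nascent ring B chair, so C7 and with it the diene can reach only one face of the dienophile; C5 is controlled relative to C10 by the E geometry of C4=C5 and by the carbonyl-exo, methyl-endo orientation, which gives the trans ring fusion (C5–H anti to C10–CH3). The step needs regio-, ring-fusion and face selectivity: regiochemistry is enforced by the tether and agrees with the electronic preference (nucleophilic C2 to the enone β-carbon C1), trans fusion should be favoured by the α-methyl group of the dienophile and by the C3 silyloxy and C4 methyl groups that crowd the carbonyl-endo array, and the face is set by the chelate; any diastereomer at C5/C10 relative to C8 would be separable before C8 is erased.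

Step 8
Reactants: 9 (2S,4aR,8aR)-2-methoxy-5,8a-dimethyl-6-[(triisopropylsilyl)oxy]-3,4,4a,7,8,8a-hexahydronaphthalen-1(2H)-one
Product: 10 (4aR,8aR)-2-methoxy-5,8a-dimethyl-6-[(triisopropylsilyl)oxy]-3,4,4a,7,8,8a-hexahydronaphthalen-1-yl trifluoromethanesulfonate
Conditions: KN(SiMe3)2, THF, −78 °C; PhNTf2, −78 → 0 °C
Reagents that add atoms: N-phenylbis(trifluoromethanesulfonimide), O=S(=O)(N(c1ccccc1)S(=O)(=O)C(F)(F)F)C(F)(F)F
Why: C10 is quaternary, so only the axial C8–H can be removed, and O-triflation of that enolate gives the enol triflate, which erases the helper stereocentre and masks the C9 carbonyl during the ring A chemistry.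

Step 9
Reactants: 10 (4aR,8aR)-2-methoxy-5,8a-dimethyl-6-[(triisopropylsilyl)oxy]-3,4,4a,7,8,8a-hexahydronaphthalen-1-yl trifluoromethanesulfonate
Product: 11 (4aS,5S,8aR)-5-(hydroxymethyl)-2-methoxy-5,8a-dimethyl-6-oxo-3,4,4a,5,6,7,8,8a-octahydronaphthalen-1-yl trifluoromethanesulfonate
Conditions: aq. HCHO (37%), Sc(OTf)3 (10 mol%), THF, rt
Reagents that add atoms: formaldehyde, C=O
Why: water-compatible Lewis-acid-catalysed Mukaiyama aldol (hydroxymethylation) occurs regiospecifically at C4 of the silyl enol ether, and formaldehyde should approach anti to the axial C10 methyl so that CH2OH becomes equatorial; the triflyloxy-substituted C8=C9 bond is too electron-poor to compete.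

Step 10
Reactants: 11 (4aS,5S,8aR)-5-(hydroxymethyl)-2-methoxy-5,8a-dimethyl-6-oxo-3,4,4a,5,6,7,8,8a-octahydronaphthalen-1-yl trifluoromethanesulfonate
Product: 13 (4aR,5S,8aR)-5-(hydroxymethyl)-2-methoxy-5,8a-dimethyl-3,4,4a,5,6,7,8,8a-octahydronaphthalen-1-yl trifluoromethanesulfonate, via tosylhydrazone 12 (not isolated)
Conditions: TsNHNH2, EtOH, 70 °C; then catecholborane, CHCl3, 0 °C → rt; NaOAc·3H2O, reflux
Reagents that add atoms: none
Why: Caglioti-type reduction, in which hydride adds to the tosylhydrazone, sulfinate is lost and the diazene extrudes N2, removes the helper oxygen at C3 under neutral conditions that the enol triflate and the free hydroxyl should tolerate.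

Step 11
Reactants: 14 (3R)-5-methoxy-3-methyl-5-oxopentanoic acid
Product: 16 (4S)-4-methyloxan-2-one, via hydroxy acid 15 (not isolated)
Conditions: LiBH4, THF, 0 °C → rt; 1 M HCl; TsOH·H2O (cat.), CH2Cl2, rt
Reagents that add atoms: none
Why: LiBH4 reduces the ester but not the lithium carboxylate, so the acid terminus becomes C15 and the reduced terminus C11, and acid-promoted lactonisation follows without touching the C13 stereocentre.

Step 12
Reactants: 16 (4S)-4-methyloxan-2-one
Product: 18 methyl (3R)-5-iodo-3-methylpentanoate, via silyl ester 17 (not isolated)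
Conditions: Me3SiI, CH2Cl2, rt; then MeOH, rt
Reagents that add atoms: iodotrimethylsilane, C[Si](C)(C)I; methanol, CO
Why: iodide opens the silyl-activated lactone by SN2 attack at the O–CH2 carbon, and methanolysis of the silyl ester under the acid formed in the flask (Fischer esterification) gives the methyl ester.

Step 13
Reactants: 13 (4aR,5S,8aR)-5-(hydroxymethyl)-2-methoxy-5,8a-dimethyl-3,4,4a,5,6,7,8,8a-octahydronaphthalen-1-yl trifluoromethanesulfonate; 18 methyl (3R)-5-iodo-3-methylpentanoate
Product: 20 methyl (3S)-5-[(4aS,5S,8aR)-5-(hydroxymethyl)-2-methoxy-5,8a-dimethyl-3,4,4a,5,6,7,8,8a-octahydronaphthalen-1-yl]-3-methylpentanoate, via alkylzinc iodide 19 (not isolated)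
Conditions: 18, Zn dust (I2-activated), DMA, 40 °C; then 13, Pd(OAc)2 (5 mol%), SPhos (10 mol%), THF/DMA, 50 °C
Reagents that add atoms: none
Why: Negishi sp2–sp3 coupling of the enol triflate with the ester-tolerant primary alkylzinc reagent forms C9–C11, with a bulky electron-rich phosphine chosen for the hindered tetrasubstituted position.

Step 14
Reactants: 20 methyl (3S)-5-[(4aS,5S,8aR)-5-(hydroxymethyl)-2-methoxy-5,8a-dimethyl-3,4,4a,5,6,7,8,8a-octahydronaphthalen-1-yl]-3-methylpentanoate
Product: 21 methyl (3S)-5-[(1S,4aS,5S,8aR)-5-(hydroxymethyl)-5,8a-dimethyl-2-oxodecahydronaphthalen-1-yl]-3-methylpentanoate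
Conditions: 1 M HCl, THF, rt
Reagents that add atoms: water, O
Why: acid hydrolysis of the methyl enol ether unveils the C8 ketone, and C9 is protonated anti to the C10 methyl and can equilibrate through the enol to the more stable isomer with the side chain equatorial, which is the configuration of the target.

Step 15
Reactants: 21 methyl (3S)-5-[(1S,4aS,5S,8aR)-5-(hydroxymethyl)-5,8a-dimethyl-2-oxodecahydronaphthalen-1-yl]-3-methylpentanoate
Product: 22 methyl (3S)-5-[(1R,4aS,5S,8aS)-5-(hydroxymethyl)-5,8a-dimethyl-2-methylidenedecahydronaphthalen-1-yl]-3-methylpentanoate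
Conditions: Ph3PCH3Br, KOtBu, toluene, rt → 60 °C
Reagents that add atoms: methyltriphenylphosphonium bromide, C[P+](c1ccccc1)(c1ccccc1)c1ccccc1.[Br-]
Why: Wittig methylenation of the C8 ketone installs the exocyclic alkene, and C9 already sits in its thermodynamic configuration, so the basic ylide should not change it.

Step 16
Reactants: 22 methyl (3S)-5-[(1R,4aS,5S,8aS)-5-(hydroxymethyl)-5,8a-dimethyl-2-methylidenedecahydronaphthalen-1-yl]-3-methylpentanoate; 23 (2E)-3-(4-acetoxyphenyl)prop-2-enoic acid
Product: 24 methyl (3S)-5-[(1R,4aS,5S,8aS)-5-({[(2E)-3-(4-acetoxyphenyl)prop-2-enoyl]oxy}methyl)-5,8a-dimethyl-2-methylidenedecahydronaphthalen-1-yl]-3-methylpentanoate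
Conditions: EDC·HCl, DMAP (cat.), CH2Cl2, 0 °C → rt
Reagents that add atoms: none
Why: Steglich esterification acylates the neopentyl primary C18 alcohol, with the phenol masked as its acetate to prevent self-condensation of the acid.

Step 17
Reactants: 24 methyl (3S)-5-[(1R,4aS,5S,8aS)-5-({[(2E)-3-(4-acetoxyphenyl)prop-2-enoyl]oxy}methyl)-5,8a-dimethyl-2-methylidenedecahydronaphthalen-1-yl]-3-methylpentanoate
Product: 25 (3S)-5-[(1R,4aS,5S,8aS)-5-({[(2E)-3-(4-hydroxyphenyl)prop-2-enoyl]oxy}methyl)-5,8a-dimethyl-2-methylidenedecahydronaphthalen-1-yl]-3-methylpentanoic acid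
Conditions: LiOH·H2O, THF/H2O, 0 °C → rt; 1 M HCl to pH 3
Reagents that add atoms: lithium hydroxide, [Li+].[OH-]
Why: the aryl acetate should cleave first, and the resulting phenoxide, conjugated to the cinnamate carbonyl on a neopentyl alcohol, deactivates that ester, so the unhindered methyl ester should be saponified selectively.

**Compound list**

1 | methyl (2S)-oxirane-2-carboxylate | COC(=O)[C@@H]1CO1 | starting material
2 | methyl (2S)-2-hydroxyhex-5-enoate | C=CCC[C@H](O)C(=O)OC | intermediate
3 | methyl (2S)-2-methoxyhex-5-enoate | C=CCC[C@H](OC)C(=O)OC | intermediate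
4 | (2S)-N,2-dimethoxy-N-methylhex-5-enamide | C=CCC[C@H](OC)C(=O)N(C)OC | intermediate
5 | 3-methylbut-3-en-2-one | CC(=O)C(C)=C | starting material
6 | (2S,5E)-N,2-dimethoxy-N,6-dimethyl-7-oxooct-5-enamide | CC(=O)/C(C)=C/CC[C@H](OC)C(=O)N(C)OC | intermediate
7 | (2S,5E)-N,2-dimethoxy-N,6-dimethyl-7-[(triisopropylsilyl)oxy]octa-5,7-dienamide | C=C(O[Si](C(C)C)(C(C)C)C(C)C)/C(C)=C/CC[C@H](OC)C(=O)N(C)OC | intermediate
8 | (4S,7E)-4-methoxy-2,8-dimethyl-9-[(triisopropylsilyl)oxy]deca-1,7,9-trien-3-one | C=C(C)C(=O)[C@@H](OC)CC/C=C(C)/C(=C)O[Si](C(C)C)(C(C)C)C(C)C | intermediate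
9 | (2S,4aR,8aR)-2-methoxy-5,8a-dimethyl-6-[(triisopropylsilyl)oxy]-3,4,4a,7,8,8a-hexahydronaphthalen-1(2H)-one | CO[C@H]1CC[C@@H]2C(C)=C(O[Si](C(C)C)(C(C)C)C(C)C)CC[C@@]2(C)C1=O | intermediate
10 | (4aR,8aR)-2-methoxy-5,8a-dimethyl-6-[(triisopropylsilyl)oxy]-3,4,4a,7,8,8a-hexahydronaphthalen-1-yl trifluoromethanesulfonate | COC1=C(OS(=O)(=O)C(F)(F)F)[C@]2(C)CCC(O[Si](C(C)C)(C(C)C)C(C)C)=C(C)[C@H]2CC1 | intermediate
11 | (4aS,5S,8aR)-5-(hydroxymethyl)-2-methoxy-5,8a-dimethyl-6-oxo-3,4,4a,5,6,7,8,8a-octahydronaphthalen-1-yl trifluoromethanesulfonate | COC1=C(OS(=O)(=O)C(F)(F)F)[C@]2(C)CCC(=O)[C@](C)(CO)[C@H]2CC1 | intermediate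
12 | 4-methylbenzenesulfonylhydrazone of 11 at the ring A ketone (C=N geometry not defined) | COC1=C(OS(=O)(=O)C(F)(F)F)[C@]2(C)CCC(=NNS(=O)(=O)c3ccc(C)cc3)[C@](C)(CO)[C@H]2CC1 | intermediate
13 | (4aR,5S,8aR)-5-(hydroxymethyl)-2-methoxy-5,8a-dimethyl-3,4,4a,5,6,7,8,8a-octahydronaphthalen-1-yl trifluoromethanesulfonate | COC1=C(OS(=O)(=O)C(F)(F)F)[C@]2(C)CCC[C@](C)(CO)[C@H]2CC1 | intermediate
14 | (3R)-5-methoxy-3-methyl-5-oxopentanoic acid | COC(=O)C[C@H](C)CC(=O)O | starting material
15 | (3S)-5-hydroxy-3-methylpentanoic acid | OCC[C@H](C)CC(=O)O | intermediate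
16 | (4S)-4-methyloxan-2-one | C[C@H]1CCOC(=O)C1 | intermediate
17 | trimethylsilyl (3R)-5-iodo-3-methylpentanoate | C[Si](C)(C)OC(=O)C[C@@H](C)CCI | intermediate
18 | methyl (3R)-5-iodo-3-methylpentanoate | COC(=O)C[C@@H](C)CCI | intermediate
19 | [(3R)-5-methoxy-3-methyl-5-oxopentyl]zinc iodide | COC(=O)C[C@@H](C)CC[Zn]I | intermediate
20 | methyl (3S)-5-[(4aS,5S,8aR)-5-(hydroxymethyl)-2-methoxy-5,8a-dimethyl-3,4,4a,5,6,7,8,8a-octahydronaphthalen-1-yl]-3-methylpentanoate | COC1=C(CC[C@H](C)CC(=O)OC)[C@]2(C)CCC[C@](C)(CO)[C@H]2CC1 | intermediate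
21 | methyl (3S)-5-[(1S,4aS,5S,8aR)-5-(hydroxymethyl)-5,8a-dimethyl-2-oxodecahydronaphthalen-1-yl]-3-methylpentanoate | O=C1CC[C@@H]2[C@@](C)(CO)CCC[C@@]2(C)[C@@H]1CC[C@H](C)CC(=O)OC | intermediate
22 | methyl (3S)-5-[(1R,4aS,5S,8aS)-5-(hydroxymethyl)-5,8a-dimethyl-2-methylidenedecahydronaphthalen-1-yl]-3-methylpentanoate | C=C1CC[C@@H]2[C@@](C)(CO)CCC[C@@]2(C)[C@@H]1CC[C@H](C)CC(=O)OC | intermediate
23 | (2E)-3-(4-acetoxyphenyl)prop-2-enoic acid | CC(=O)Oc1ccc(/C=C/C(=O)O)cc1 | starting material
24 | methyl (3S)-5-[(1R,4aS,5S,8aS)-5-({[(2E)-3-(4-acetoxyphenyl)prop-2-enoyl]oxy}methyl)-5,8a-dimethyl-2-methylidenedecahydronaphthalen-1-yl]-3-methylpentanoate | C=C1CC[C@@H]2[C@@](C)(COC(=O)/C=C/c3ccc(OC(C)=O)cc3)CCC[C@@]2(C)[C@@H]1CC[C@H](C)CC(=O)OC | intermediate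
25 | (3S)-5-[(1R,4aS,5S,8aS)-5-({[(2E)-3-(4-hydroxyphenyl)prop-2-enoyl]oxy}methyl)-5,8a-dimethyl-2-methylidenedecahydronaphthalen-1-yl]-3-methylpentanoic acid (CNP0389065.1) | C=C1CC[C@@H]2[C@@](C)(COC(=O)/C=C/c3ccc(O)cc3)CCC[C@@]2(C)[C@@H]1CC[C@H](C)CC(=O)O | target

**Step count**

Total steps: 17. Longest linear sequence: 15 steps (steps 1–10 and 13–17, from 1); steps 11–12 make the side-chain fragment that joins at step 13.

**Steps most likely to fail, with fallbacks**

Step 7. The risk is loss of ring-fusion and face control in the cycloaddition. The Lewis acid may also strip the silyl group and leave open-chain protodesilylated material, or the reaction may leak through a non-chelated or carbonyl-endo transition state to the cis-fused or face-mismatched adduct. The fallback sets out from 8 and returns at 9, and activates the diene as an anion instead of activating the dienophile as a Lewis acid complex. Desilylation of 8 (HF·pyridine, pyridine, THF, 0 °C) should give the diketone (4S,7E)-4-methoxy-2,8-dimethyldeca-1,7-diene-3,9-dione F1. Kinetic deprotonation of its methyl ketone with LiN(SiMe3)2 (THF, −78 °C; the tertiary, methoxy-bearing C8–H is the slower site) should give the cross-conjugated lithium dienolate, in which lithium is chelated by the C9 carbonyl and the C8 methoxy group. Warming to −20 °C should bring about the anion-accelerated cycloaddition (sequential Michael–Michael ring closure), and the resulting C3 lithium enolate is silylated in the same flask with iPr3SiOTf to return to 9.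

Step 13. The risk is slow oxidative addition and transmetalation at the tetrasubstituted, methoxy-substituted enol triflate next to quaternary C10, with protonolysis of the alkylzinc reagent by the free C18 hydroxyl and β-hydride elimination competing. The fallback sets out from 13 (together with 18) and returns at 20: nickel-catalysed reductive cross-electrophile coupling (NiBr2·glyme, 4,4′-di-tert-butyl-2,2′-bipyridine, Mn powder, DMA, rt). Zerovalent nickel inserts into the enol triflate and captures the alkyl radical generated from iodide 18, so no organozinc reagent and no transmetalation is needed. This fallback makes no new compound (F0).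

Step 9. The risk is a slow, reversible aldol addition at the hindered tetrasubstituted enol ether, with hydrolysis of the silyl enol ether to the C4–H ketone or retro-aldol loss of formaldehyde outrunning C–C bond formation. The fallback sets out from 10 and returns at 11: irreversible alkylation with a formyl cation equivalent, followed by adjustment of the oxidation level. 1,3-Dithian-2-ylium tetrafluoroborate (CH2Cl2, −78 °C) should alkylate 10 at C4, again anti to the C10 methyl, to give the dithianyl ketone (4aS,5R,8aR)-5-(1,3-dithian-2-yl)-2-methoxy-5,8a-dimethyl-6-oxo-3,4,4a,5,6,7,8,8a-octahydronaphthalen-1-yl trifluoromethanesulfonate F2. Dithiane removal (MeI, CaCO3, aq. MeCN) should give the keto aldehyde (4aS,5S,8aR)-5-formyl-2-methoxy-5,8a-dimethyl-6-oxo-3,4,4a,5,6,7,8,8a-octahydronaphthalen-1-yl trifluoromethanesulfonate F3, which cannot enolise at the quaternary C4. NaBH(OAc)3 (benzene, rt), which reduces aldehydes but not hindered ketones, should then give 11.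

Further compounds
F1 | step 7 | (4S,7E)-4-methoxy-2,8-dimethyldeca-1,7-diene-3,9-dione | C=C(C)C(=O)[C@@H](OC)CC/C=C(C)/C(C)=O
F0 | step 13 | none | none
F2 | step 9 | (4aS,5R,8aR)-5-(1,3-dithian-2-yl)-2-methoxy-5,8a-dimethyl-6-oxo-3,4,4a,5,6,7,8,8a-octahydronaphthalen-1-yl trifluoromethanesulfonate | COC1=C(OS(=O)(=O)C(F)(F)F)[C@]2(C)CCC(=O)[C@](C)(C3SCCCS3)[C@H]2CC1
F3 | step 9 | (4aS,5S,8aR)-5-formyl-2-methoxy-5,8a-dimethyl-6-oxo-3,4,4a,5,6,7,8,8a-octahydronaphthalen-1-yl trifluoromethanesulfonate | COC1=C(OS(=O)(=O)C(F)(F)F)[C@]2(C)CCC(=O)[C@](C)(C=O)[C@H]2CC1
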